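C1 is the lactone carbonyl and the chain runs to C22. The acyloxy carbon C7, the cyclopropane C8-C9-C10, the E alkene C11=C12 and the carbinol C13 sit in one unbroken row. This row is what remains when a C7=C8/C10=C11 skipped diene carrying a C12-C13 oxirane ionises at C12 and is quenched at C7 by the C1 carboxyl, five methylenes away.
Retrosynthesis cuts O14-Si first. It then cuts C8-C10 and C7-O(acyl) together, so cyclopropane and oxocan-2-one open at once to an acyclic vinyl oxirane. Last come the oxirane C-O bonds, C13-C14 and C8-C9.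
In the forward direction C1-C8 (an oct-7-ynoate) is joined to C9-C13 (a pentenynyl bromide) by alkenyl-allyl coupling, and C14-C22 ((Z)-non-3-enal) is added at C13. The oxirane is the first ring, and the three- and eight-membered rings then form in one operation.
A Sharpless kinetic-resolution epoxidation with D-(-)-DIPT sets C12, C13 and C14, and a Mitsunobu inversion corrects C14 to S. The cascade relays C12 to C10, C8 and C7 while C13 keeps its oxygen.
The 7E and 12E geometries come from syn hydrozirconation. The 10E and 16Z alkenes are bought.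

Key step: step 12

Remark: the carboxyl is carried as its tert-butyl ester. No free acid therefore ever sits beside the vinyl oxirane, and ring closure is made irreversible by loss of isobutene. The three starting materials are assumed to be bought as single geometric isomers. In zirconocene SMILES the cyclopentadienyl rings are written sigma-bound for notation only.

Step 1
Reactants: 1 oct-7-ynoic acid
Product: 2 tert-butyl oct-7-ynoate
Conditions: Cl3CC(=NH)OtBu, BF3·OEt2 (cat.), cyclohexane/CH2Cl2, rt
Reagents that add atoms: tert-butyl 2,2,2-trichloroacetimidate, CC(C)(C)OC(=N)C(Cl)(Cl)Cl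
Why: Acid-catalysed imidate alkylation of a carboxylic acid should tert-butylate the acid under nearly neutral conditions without touching the terminal alkyne, and the resulting ester tolerates Schwartz reagent, carbonate in methanol and silylation later on.

Step 2
Reactants: 3 (E)-pent-2-en-4-yn-1-ol
Product: 6 (E)-5-(trimethylsilyl)pent-2-en-4-yn-1-ol, via dilithio derivative 4 (not isolated), via O,C-bis(trimethylsilyl) derivative 5 (not isolated)
Conditions: n-BuLi (2.1 equiv), THF, -78 °C; TMSCl (2.2 equiv), -78 °C to rt; 1 M aq. HCl, rt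
Reagents that add atoms: chlorotrimethylsilane, C[Si](C)(C)Cl
Why: Double deprotonation, double silylation and selective hydrolysis of the labile O-Si bond is the standard C-silyl protection of an alkynol, and it masks the acidic C-H and the alkyne terminus for the palladium coupling.

Step 3
Reactants: 6 (E)-5-(trimethylsilyl)pent-2-en-4-yn-1-ol
Product: 7 [(E)-5-bromopent-3-en-1-yn-1-yl]trimethylsilane
Conditions: CBr4, PPh3, CH2Cl2, 0 °C
Reagents that add atoms: tetrabromomethane, BrC(Br)(Br)Br
Why: The Appel reaction should replace the primary allylic hydroxyl by bromide through SN2 at the unhindered CH2 under neutral conditions, without allylic transposition or loss of the E geometry.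

Step 4
Reactants: 2 tert-butyl oct-7-ynoate; 7 [(E)-5-bromopent-3-en-1-yn-1-yl]trimethylsilane
Product: 9 tert-butyl (7E,10E)-13-(trimethylsilyl)trideca-7,10-dien-12-ynoate, via (E)-alkenylzirconocene chloride 8 (not isolated)
Conditions: 2, Cp2ZrHCl (1.1 equiv), THF, rt, dark; then 7, Pd(PPh3)4 (5 mol %), 0 °C to rt
Reagents that add atoms: none
Why: Syn hydrozirconation of the terminal alkyne places zirconium on C8 and fixes 7E, and the Negishi-type palladium-catalysed alkenyl-allyl cross-coupling should join C8 to the unsubstituted allyl terminus C9 with both alkene geometries retained, the silyl cap shielding the far alkyne carbon.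

Step 5
Reactants: 9 tert-butyl (7E,10E)-13-(trimethylsilyl)trideca-7,10-dien-12-ynoate
Product: 10 tert-butyl (7E,10E)-trideca-7,10-dien-12-ynoate
Conditions: K2CO3 (0.2 equiv), MeOH, 0 °C to rt
Reagents that add atoms: none
Why: Carbonate-catalysed methanolytic protodesilylation cleaves only the alkynyl C-Si bond, since the base is too weak to attack the tert-butyl ester or to move the skipped diene into conjugation.

Step 6
Reactants: 11 (Z)-non-3-en-1-ol
Product: 12 (Z)-non-3-enal
Conditions: IBX (1.3 equiv), DMSO/THF, rt; used at once without chromatography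
Reagents that add atoms: none
Why: IBX oxidation stops at the aldehyde under neutral, non-enolising conditions, so the Z beta,gamma-alkene should neither migrate into conjugation nor isomerise before the aldehyde is consumed in step 7.

Step 7
Reactants: 10 tert-butyl (7E,10E)-trideca-7,10-dien-12-ynoate; 12 (Z)-non-3-enal
Product: 16 tert-butyl (7E,10E,12E,16Z)-14-hydroxydocosa-7,10,12,16-tetraenoate (racemic at C14), via dienylzirconocene chloride 13 (not isolated), via dienyl(methyl)zinc 14 (not isolated), via methylzinc alkoxide 15 (not isolated)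
Conditions: 10, Cp2ZrHCl (1.1 equiv), CH2Cl2, rt; Me2Zn (1.1 equiv, toluene), -65 °C; 12, 0 °C; aq. NaHCO3
Reagents that add atoms: none
Why: The terminal alkyne is hydrozirconated far faster than the internal alkenes or the tert-butyl ester and gives the 12E dienyl metal, and zirconium-to-zinc exchange (Wipf protocol) provides a weakly basic alkenylzinc that should add 1,2 to the enolisable aldehyde to form C13-C14, with C14 left racemic for resolution in step 8.

Step 8
Reactants: 16 tert-butyl (7E,10E,12E,16Z)-14-hydroxydocosa-7,10,12,16-tetraenoate (racemic)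
Product: 17 tert-butyl (7E,10E,12R,13R,14R,16Z)-12,13-epoxy-14-hydroxydocosa-7,10,16-trienoate (trans oxirane, erythro)
Conditions: Ti(OiPr)4 (0.15 equiv), D-(-)-DIPT (0.2 equiv), TBHP (0.55 equiv, isooctane), 4 Å MS, CH2Cl2, -20 °C; non-acidic work-up, Et3N-washed silica
Reagents that add atoms: tert-butyl hydroperoxide, CC(C)(C)OO
Why: In the Sharpless kinetic-resolution epoxidation with D-(-)-DIPT only the 14R enantiomer reacts at a useful rate, titanium delivers oxygen solely to the allylic C12=C13 bond on the face set by the tartrate, and the erythro epoxy alcohol results, so C12 (R), C13 (R) and C14 (R) are fixed together.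

Step 9
Reactants: 17 tert-butyl (7E,10E,12R,13R,14R,16Z)-12,13-epoxy-14-hydroxydocosa-7,10,16-trienoate
Product: 18 tert-butyl (7E,10E,12R,13R,14S,16Z)-12,13-epoxy-14-[(4-nitrobenzoyl)oxy]docosa-7,10,16-trienoate
Conditions: 4-O2NC6H4CO2H, PPh3, DIAD, toluene, -10 °C to rt
Reagents that add atoms: 4-nitrobenzoic acid, O=C(O)c1ccc(cc1)[N+](=O)[O-]
Why: The Mitsunobu esterification displaces the activated C14 oxygen by SN2 with inversion (14R to 14S), the routine way from erythro to threo epoxy alcohols, and the acidic nitrobenzoic acid favours substitution over elimination while the oxirane carbons are untouched.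

Step 10
Reactants: 18 tert-butyl (7E,10E,12R,13R,14S,16Z)-12,13-epoxy-14-[(4-nitrobenzoyl)oxy]docosa-7,10,16-trienoate
Product: 19 tert-butyl (7E,10E,12R,13R,14S,16Z)-12,13-epoxy-14-hydroxydocosa-7,10,16-trienoate (threo)
Conditions: K2CO3 (0.2 equiv), MeOH, 0 °C
Reagents that add atoms: none
Why: Base-catalysed transesterification removes the electron-poor aryl ester by acyl-oxygen cleavage, so C14 keeps its configuration, much faster than methoxide can touch the tert-butyl ester, and the low temperature holds back Payne migration.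

Step 11
Reactants: 19 tert-butyl (7E,10E,12R,13R,14S,16Z)-12,13-epoxy-14-hydroxydocosa-7,10,16-trienoate
Product: 20 tert-butyl (7E,10E,12R,13S,14S,16Z)-14-[(tert-butyldimethylsilyl)oxy]-12,13-epoxydocosa-7,10,16-trienoate
Conditions: TBSCl, imidazole, DMF, rt
Reagents that add atoms: tert-butylchlorodimethylsilane, CC(C)(C)[Si](C)(C)Cl
Why: Corey silylation with the chloride and imidazole protects the secondary alcohol without any Lewis acid that could open the vinyl oxirane; the change of the C13 descriptor from R to S reflects only the new priority of the silyloxy branch.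

Step 12
Reactants: 20 tert-butyl (7E,10E,12R,13S,14S,16Z)-14-[(tert-butyldimethylsilyl)oxy]-12,13-epoxydocosa-7,10,16-trienoate
Product: 22 (8R)-8-[(1R,2S)-2-{(1E,3S,4S,6Z)-4-[(tert-butyldimethylsilyl)oxy]-3-hydroxydodeca-1,6-dien-1-yl}cyclopropyl]oxocan-2-one, via tert-butoxy oxocarbenium zwitterion 21 (not isolated)
Conditions: Sc(OTf)3 (10 mol %), 2,6-di-tert-butyl-4-methylpyridine (20 mol %), (CF3)2CHOH/CH2Cl2 1:4, slow addition of 20 to 1 mM, -40 to -10 °C; Et3N quench
Reagents that add atoms: none
Why: Proposed new method: scandium(III) in a strongly ionising, barely nucleophilic medium loosens the allylic C12-O bond of the oxirane, the C7=C8 pi bond attacks C10 on the face opposite that oxygen (SN2', the alkene moving to C11=C12), the charge arriving at C7 as a bisected cyclopropylcarbinyl cation is taken up by the carbonyl oxygen of the tert-butyl ester, and ion 21 then loses isobutene irreversibly, its proton releasing O13 and the catalyst. The nearest established processes are the solvolysis of homoallylic sulfonates in which a neighbouring carboxyl group traps the cyclopropylcarbinyl cation as a cyclopropyl delta-lactone, and the use of tert-butyl esters and carbonates as terminating nucleophiles of Lewis-acid epoxide cascades, but a vinyl oxirane as trigger and an eight-membered ring as terminus are untested. The cyclopropane closes 3-exo (C8 to C10, both reacting pi bonds outside the new ring) and the oxocanone closes 8-exo (O to C7). C10 (S) is dictated by C12 (R) through anti attack on the s-trans vinyl-oxirane conformer, which also makes C11=C12 E; C8 (R) follows from the preference for the trans-1,2-disubstituted ring, C7 (R) from anti addition of C10 and oxygen across the E C7=C8 bond, and C13 keeps its C-O bond while C14 is a spectator. The step needs attack at C10 rather than C12, capture at C7 ahead of cyclobutyl or homoallyl leakage and hydride shift, and no outside nucleophile: the E C10=C11 bond cannot fit into the five-membered ring that C12 attack would give, the silyl ether removes O14 as a competitor and disfavours C13-O cleavage inductively, the ester leaves no acid or carboxylate to open the oxirane directly, and high dilution with a hindered pyridine buffer suppresses bimolecular capture and protic decomposition.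

Step 13
Reactants: 22 (8R)-8-[(1R,2S)-2-{(1E,3S,4S,6Z)-4-[(tert-butyldimethylsilyl)oxy]-3-hydroxydodeca-1,6-dien-1-yl}cyclopropyl]oxocan-2-one
Product: 23 (8R)-8-{(1R,2S)-2-[(1E,3S,4S,6Z)-3,4-dihydroxydodeca-1,6-dien-1-yl]cyclopropyl}oxocan-2-one (CNP0157264.1)
Conditions: TBAF/AcOH (1:1), THF, 0 °C to rt
Reagents that add atoms: none
Why: Fluoride-induced desilylation buffered with acetic acid cleaves the Si-O bond only, so no stereocentre is touched, the lactone is not opened by alkoxide, and the ionisable allylic C13 carbinol next to the vinylcyclopropane sees no strong acid.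

Compound list
1 | oct-7-ynoic acid | C#CCCCCCC(=O)O | starting material
2 | tert-butyl oct-7-ynoate | C#CCCCCCC(=O)OC(C)(C)C | intermediate
3 | (E)-pent-2-en-4-yn-1-ol | C#C/C=C/CO | starting material
4 | O,C-dilithio derivative of 3 | [Li]C#C/C=C/CO[Li] | intermediate
5 | trimethyl{[(E)-5-(trimethylsilyl)pent-2-en-4-yn-1-yl]oxy}silane | C[Si](C)(C)C#C/C=C/CO[Si](C)(C)C | intermediate
6 | (E)-5-(trimethylsilyl)pent-2-en-4-yn-1-ol | C[Si](C)(C)C#C/C=C/CO | intermediate
7 | [(E)-5-bromopent-3-en-1-yn-1-yl]trimethylsilane | C[Si](C)(C)C#C/C=C/CBr | intermediate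
8 | tert-butyl (E)-8-[chlorobis(cyclopentadienyl)zirconio]oct-7-enoate | CC(C)(C)OC(=O)CCCCC/C=C/[Zr](Cl)(C1C=CC=C1)C1C=CC=C1 | intermediate
9 | tert-butyl (7E,10E)-13-(trimethylsilyl)trideca-7,10-dien-12-ynoate | C[Si](C)(C)C#C/C=C/C/C=C/CCCCCC(=O)OC(C)(C)C | intermediate
10 | tert-butyl (7E,10E)-trideca-7,10-dien-12-ynoate | C#C/C=C/C/C=C/CCCCCC(=O)OC(C)(C)C | intermediate
11 | (Z)-non-3-en-1-ol | CCCCC/C=C\CCO | starting material
12 | (Z)-non-3-enal | CCCCC/C=C\CC=O | intermediate
13 | tert-butyl (7E,10E,12E)-13-[chlorobis(cyclopentadienyl)zirconio]trideca-7,10,12-trienoate | CC(C)(C)OC(=O)CCCCC/C=C/C/C=C/C=C/[Zr](Cl)(C1C=CC=C1)C1C=CC=C1 | intermediate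
14 | tert-butyl (7E,10E,12E)-13-(methylzincio)trideca-7,10,12-trienoate | CC(C)(C)OC(=O)CCCCC/C=C/C/C=C/C=C/[Zn]C | intermediate
15 | methylzinc alkoxide of 16 (racemic at C14) | CCCCC/C=C\CC(O[Zn]C)/C=C/C=C/C/C=C/CCCCCC(=O)OC(C)(C)C | intermediate
16 | tert-butyl (7E,10E,12E,16Z)-14-hydroxydocosa-7,10,12,16-tetraenoate, racemic at C14 | CCCCC/C=C\CC(O)/C=C/C=C/C/C=C/CCCCCC(=O)OC(C)(C)C | intermediate
17 | tert-butyl (7E,10E,12R,13R,14R,16Z)-12,13-epoxy-14-hydroxydocosa-7,10,16-trienoate | CCCCC/C=C\C[C@@H](O)[C@H]1O[C@@H]1/C=C/C/C=C/CCCCCC(=O)OC(C)(C)C | intermediate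
18 | tert-butyl (7E,10E,12R,13R,14S,16Z)-12,13-epoxy-14-[(4-nitrobenzoyl)oxy]docosa-7,10,16-trienoate | CCCCC/C=C\C[C@H](OC(=O)c2ccc(cc2)[N+](=O)[O-])[C@H]1O[C@@H]1/C=C/C/C=C/CCCCCC(=O)OC(C)(C)C | intermediate
19 | tert-butyl (7E,10E,12R,13R,14S,16Z)-12,13-epoxy-14-hydroxydocosa-7,10,16-trienoate | CCCCC/C=C\C[C@H](O)[C@H]1O[C@@H]1/C=C/C/C=C/CCCCCC(=O)OC(C)(C)C | intermediate
20 | tert-butyl (7E,10E,12R,13S,14S,16Z)-14-[(tert-butyldimethylsilyl)oxy]-12,13-epoxydocosa-7,10,16-trienoate | CCCCC/C=C\C[C@H](O[Si](C)(C)C(C)(C)C)[C@H]1O[C@@H]1/C=C/C/C=C/CCCCCC(=O)OC(C)(C)C | intermediate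
21 | 2-tert-butoxy-oxocan-1-ium-1-ene / C13 alkoxide zwitterion (scandium on O13 omitted) | CCCCC/C=C\C[C@H](O[Si](C)(C)C(C)(C)C)[C@@H]([O-])/C=C/[C@@H]1C[C@H]1[C@H]1CCCCCC(OC(C)(C)C)=[O+]1 | intermediate
22 | (8R)-8-[(1R,2S)-2-{(1E,3S,4S,6Z)-4-[(tert-butyldimethylsilyl)oxy]-3-hydroxydodeca-1,6-dien-1-yl}cyclopropyl]oxocan-2-one | CCCCC/C=C\C[C@H](O[Si](C)(C)C(C)(C)C)[C@@H](O)/C=C/[C@@H]1C[C@H]1[C@H]1CCCCCC(=O)O1 | intermediate
23 | (8R)-8-{(1R,2S)-2-[(1E,3S,4S,6Z)-3,4-dihydroxydodeca-1,6-dien-1-yl]cyclopropyl}oxocan-2-one | CCCCC/C=C\C[C@H](O)[C@@H](O)/C=C/[C@@H]1C[C@H]1[C@H]1CCCCCC(=O)O1 | target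

Total steps: 13
Longest linear sequence: 11 steps (from 3: steps 2, 3, 4, 5, 7, 8, 9, 10, 11, 12, 13)

Steps most likely to fail

Step 12. Closure of the eight-membered ring may be too slow. The charge would then drain away by hydride shift to a ketone, by proton loss, by cyclobutyl or homoallyl rearrangement or by solvent capture. The oxirane may also ionise without any help from the C7=C8 bond.

The fallback gives up the cascade and builds the two rings separately with known reactions. It sets out from 20 and comes back at 22.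
- Periodic acid (H5IO6, Et2O/THF, 0 °C) cleaves the oxirane of 20 and releases the eastern half as (2S,4Z)-2-[(tert-butyldimethylsilyl)oxy]dec-4-enal F1.
- For the western half, commercial tert-butyldimethyl(prop-2-yn-1-yloxy)silane is hydroborated (Cy2BH) and transmetalated (Et2Zn). It is then added to commercial methyl 7-oxoheptanoate under catalysis by the enantiomer of 3-exo-morpholinoisoborneol that delivers the 7R carbinol. This gives methyl (7R,8E)-10-[(tert-butyldimethylsilyl)oxy]-7-hydroxydec-8-enoate F2.
- Hydroxyl-directed Furukawa-Simmons-Smith cyclopropanation (Et2Zn, CH2I2, CH2Cl2) delivers methylene syn to the zinc alkoxide. It should give the trans ring in the relative configuration of the target, methyl (7R)-7-[(1R,2R)-2-{[(tert-butyldimethylsilyl)oxy]methyl}cyclopropyl]-7-hydroxyheptanoate F3.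
- Saponification (LiOH, THF/H2O) gives the hydroxy acid (7R)-7-[(1R,2R)-2-{[(tert-butyldimethylsilyl)oxy]methyl}cyclopropyl]-7-hydroxyheptanoic acid F4.
- Shiina or Yamaguchi lactonisation at high dilution closes (8R)-8-[(1R,2R)-2-{[(tert-butyldimethylsilyl)oxy]methyl}cyclopropyl]oxocan-2-one F5.
- HF·pyridine frees (8R)-8-[(1R,2R)-2-(hydroxymethyl)cyclopropyl]oxocan-2-one F6.
- Dess-Martin oxidation gives (1R,2R)-2-[(2R)-8-oxooxocan-2-yl]cyclopropane-1-carbaldehyde F7.
- Takai olefination (CHI3, CrCl2, THF) gives (8R)-8-{(1R,2R)-2-[(E)-2-iodoethenyl]cyclopropyl}oxocan-2-one F8.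
- Nozaki-Hiyama-Kishi coupling of F8 with F1 (CrCl2, NiCl2 cat., DMSO/THF) forms C12-C13. It gives 22 together with its C13 epimer, the (13R)-alcohol F9.
- The mixture is oxidised (Dess-Martin) to the C13 enone (8R)-8-[(1R,2S)-2-{(1E,4S,6Z)-4-[(tert-butyldimethylsilyl)oxy]-3-oxododeca-1,6-dien-1-yl}cyclopropyl]oxocan-2-one F10.
- F10 is reduced 1,2 with catecholborane and the CBS catalyst enantiomer matched to the Felkin-Anh preference of the alpha-silyloxy ketone for the 13,14-syn alcohol. This gives 22.

Step 7. The aldehyde may be enolised, or its beta,gamma-alkene may migrate into conjugation before addition. Methyl transfer from zinc or partial ester reduction by Schwartz reagent may also erode the coupling.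

The fallback replaces the zinc reagent by a non-basic organochromium species. It sets out from 10 and comes back at 16. Hydrozirconation of 10 to 13 is followed by iodinolysis (I2, THF, 0 °C), which gives tert-butyl (7E,10E,12E)-13-iodotrideca-7,10,12-trienoate F11. F11 can be purified and stored. It is then coupled with freshly made 12 under Nozaki-Hiyama-Kishi conditions (CrCl2, NiCl2 cat., DMSO/THF, rt) to give 16.

Step 4. The alkenyl group may be delivered to the wrong position of the enynyl pi-allyl palladium intermediate, giving branched or allene-type coupling. The allyl geometry may also scramble by pi-sigma-pi isomerisation.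

The fallback forms C8-C9 as an sp-sp3 bond and sets 7E afterwards. It sets out from 2 and 7 and comes back at 10.
- Copper-mediated coupling of the terminal alkyne 2 with bromide 7 (CuI, NaI, Cs2CO3, DMF, rt) gives tert-butyl (10E)-13-(trimethylsilyl)tridec-10-ene-7,12-diynoate F12.
- Ruthenium-catalysed trans-hydrosilylation ([Cp*Ru(MeCN)3]PF6, (EtO)3SiH, CH2Cl2) should address the unshielded C7-C8 alkyne. It gives tert-butyl (7Z,10E)-8-(triethoxysilyl)-13-(trimethylsilyl)trideca-7,10-dien-12-ynoate F13, drawn as the 8-silyl regioisomer; the 7-silyl isomer converges on the same product.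
- TBAF with catalytic CuI removes the vinylic and the alkynyl silicon in one operation with retention of geometry and gives 10.

Further compounds
F1 | step 12 | (2S,4Z)-2-[(tert-butyldimethylsilyl)oxy]dec-4-enal | CCCCC/C=C\C[C@H](O[Si](C)(C)C(C)(C)C)C=O
F2 | step 12 | methyl (7R,8E)-10-[(tert-butyldimethylsilyl)oxy]-7-hydroxydec-8-enoate | CC(C)(C)[Si](C)(C)OC/C=C/[C@H](O)CCCCCC(=O)OC
F3 | step 12 | methyl (7R)-7-[(1R,2R)-2-{[(tert-butyldimethylsilyl)oxy]methyl}cyclopropyl]-7-hydroxyheptanoate | CC(C)(C)[Si](C)(C)OC[C@@H]1C[C@H]1[C@H](O)CCCCCC(=O)OC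
F4 | step 12 | (7R)-7-[(1R,2R)-2-{[(tert-butyldimethylsilyl)oxy]methyl}cyclopropyl]-7-hydroxyheptanoic acid | CC(C)(C)[Si](C)(C)OC[C@@H]1C[C@H]1[C@H](O)CCCCCC(=O)O
F5 | step 12 | (8R)-8-[(1R,2R)-2-{[(tert-butyldimethylsilyl)oxy]methyl}cyclopropyl]oxocan-2-one | CC(C)(C)[Si](C)(C)OC[C@@H]1C[C@H]1[C@H]1CCCCCC(=O)O1
F6 | step 12 | (8R)-8-[(1R,2R)-2-(hydroxymethyl)cyclopropyl]oxocan-2-one | OC[C@@H]1C[C@H]1[C@H]1CCCCCC(=O)O1
F7 | step 12 | (1R,2R)-2-[(2R)-8-oxooxocan-2-yl]cyclopropane-1-carbaldehyde | O=C[C@@H]1C[C@H]1[C@H]1CCCCCC(=O)O1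
F8 | step 12 | (8R)-8-{(1R,2R)-2-[(E)-2-iodoethenyl]cyclopropyl}oxocan-2-one | I/C=C/[C@@H]1C[C@H]1[C@H]1CCCCCC(=O)O1
F9 | step 12 | C13 epimer of 22, the (13R)-alcohol | CCCCC/C=C\C[C@H](O[Si](C)(C)C(C)(C)C)[C@H](O)/C=C/[C@@H]1C[C@H]1[C@H]1CCCCCC(=O)O1
F10 | step 12 | (8R)-8-[(1R,2S)-2-{(1E,4S,6Z)-4-[(tert-butyldimethylsilyl)oxy]-3-oxododeca-1,6-dien-1-yl}cyclopropyl]oxocan-2-one | CCCCC/C=C\C[C@H](O[Si](C)(C)C(C)(C)C)C(=O)/C=C/[C@@H]1C[C@H]1[C@H]1CCCCCC(=O)O1
F11 | step 7 | tert-butyl (7E,10E,12E)-13-iodotrideca-7,10,12-trienoate | I/C=C/C=C/C/C=C/CCCCCC(=O)OC(C)(C)C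
F12 | step 4 | tert-butyl (10E)-13-(trimethylsilyl)tridec-10-ene-7,12-diynoate | C[Si](C)(C)C#C/C=C/CC#CCCCCCC(=O)OC(C)(C)C
F13 | step 4 | tert-butyl (7Z,10E)-8-(triethoxysilyl)-13-(trimethylsilyl)trideca-7,10-dien-12-ynoate | C[Si](C)(C)C#C/C=C/C/C(=C/CCCCCC(=O)OC(C)(C)C)[Si](OCC)(OCC)OCC
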